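## The problem

Compound 6 is a hexabrominated 2,2'-dihydroxydiphenyl ether, C12H4Br6O3. It has no stereocentre and no ring beyond its two benzene rings, so the task is one of connection and substitution pattern only.

Ring A is a 2,4-dibromophenol unit (hydroxyl at C1, bromine at C2 and C4) that carries the ether oxygen at C6. Ring B is a tetrabromocatechol (bromine at C3' to C6') whose oxygen at C1' is the ether oxygen and whose oxygen at C2' is free.

The single strategic bond is the diaryl ether. It joins two electron-poor, crowded rings: ring B is hexasubstituted and its ether oxygen is flanked by a hydroxyl and a bromine, so ionic or copper-mediated aryl ether formation would be slow.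

Six aryl C–Br bonds rule out organolithium reagents, zerovalent palladium, dissolving metals and hydrogenation late in the route.

The most fragile feature is the ring-A hydroxyl and the ring-B bromine at C6', both ortho to the same ether oxygen. Base with heat, or ultraviolet light, can close them to a dioxin ring by displacement of bromide. The final operations must therefore be neutral or acidic, cool and free of short-wavelength light.

A direct solution is possible because ring B, at the quinone oxidation level, is the symmetric tetrabromo-o-benzoquinone 2. All four of its ring carbons are blocked by bromine, so a radical derived from it can bond only through oxygen, and both oxygens are equivalent. In 2,4-dibromophenol 1, C6 is the only ortho or para carbon that bears hydrogen, and hence the only one where a new bond can be made permanent by rearomatisation. The formulas of 1 and 2 add up exactly to that of 6.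

## Retrosynthesis

**From 6 to dienone 5.** No skeletal bond is cut in the first move. The hydrogen on O1 of ring A in 6 is shifted to C6, which gives the cyclohexa-2,4-dienone 5. This retro-tautomerisation comes before any bond cleavage because it shows the ether oxygen on an sp3 carbon next to a carbonyl group, that is, on the ortho carbon of a phenoxyl unit. Forward, enolisation of a 6H-dienone to a phenol is strongly downhill and needs no reagent. It is the irreversible step that locks the new bond.

**From 5 to radicals 3 and 4.** The C6–O bond of 5 is cut homolytically into the 2,4-dibromophenoxyl radical 3 and the neutral tetrabromosemiquinone radical 4.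
- The neighbouring cut, O–C1' on the ring-B side, would need a ring-A oxygen nucleophile to attack a fully substituted, unactivated ring B next to a hydroxyl, with two competing catechol oxygens on ring A.
- Cutting C–Br bonds first (late bromination) could only deliver the two ring-A bromines, never the four of ring B.
- The C6–O cut divides the molecule into two six-carbon halves that each keep all their bromines and oxygens.
- Forward, 4 must react at oxygen, which its four bromines enforce, and 3 must react at C6 and not at O, C2 or C4.

**From 3 and 4 to 1 and 2.** The pair 3 and 4 differs from phenol 1 and quinone 2 only in the place of one hydrogen atom, so no further bond is cut. Returning the hydrogen from the oxygen of 4 to the oxygen of 3 gives the two purchasable partners, and the route shrinks to one step. The forward reaction must make 3 and 4 together and without free aryloxide. The phenolate of 1 would be expected to add to C4 or C5 of 2 and expel bromide, giving an ether at the wrong atoms. The pair is therefore to be made from neutral 1 by hydrogen atom transfer to visible-light-excited 2. This also keeps base and ultraviolet light away from 6.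

## Roads not taken

**Alternative 1:** The cut goes through ring B. Bonds C2'–C3' and C6'–C1' are opened. C3'–C6' with their four bromines come from tetrabromothiophene 1,1-dioxide A1. C1'–C2', with the ether oxygen already in place, come from the alkynyl boronate 2-[(2-methoxyphenoxy)ethynyl]-4,4,5,5-tetramethyl-1,3,2-dioxaborolane A2.
- Forward key step: A1 and A2 would combine in a Diels–Alder reaction of inverse electron demand. Cheletropic loss of the sulfonyl bridge would give the benzene ring of 2-[2,3,4,5-tetrabromo-6-(2-methoxyphenoxy)phenyl]-4,4,5,5-tetramethyl-1,3,2-dioxaborolane A3. Oxidation of the C–B bond, cleavage of the methyl ether and hydroxyl-directed dibromination of ring A would complete 6.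
- Merits: the ether oxygen rides in on the alkyne, so no diaryl ether is made at a crowded arene. The symmetric diene removes any question of orientation. Extrusion makes the cycloaddition irreversible. The last bromination is safe because ring B has no free position and the ring-A hydroxyl directs to C2 and C4.
- Weak points: neither A1 nor A2 can be bought. A1 needs a forcing peracid oxidation of its parent thiophene and tends to dimerise. A2 combines an acid-labile aryl ynol ether with an alkynyl boronate prone to protodeboronation and takes several steps. A3 is still three functional-group operations from 6, for roughly nine steps in all.
- Comparison: this road is better in certainty of substitution pattern, since no regiochemical or homocoupling question arises. The chosen plan sets against it a single step from two bought compounds that already hold all six bromines and all three oxygens, so a failed attempt costs little.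

**Alternative 2:** The cut removes both oxygens of ring B from C6 of ring A. C6 becomes a carbene carbon in the quinone diazide 2,4-dibromo-6-diazocyclohexa-2,4-dien-1-one A4, reachable from 1 by nitration at C6, reduction and diazotisation. Ring B is again quinone 2.
- Forward key step: dirhodium tetraacetate Rh2(OAc)4 would expel the diazo nitrogen from A4. A carbonyl oxygen of 2 would add to the carbenoid and the resulting ylide would close to the 1,3-dioxole of 3',5',4,5,6,7-hexabromospiro[1,3-benzodioxole-2,1'-cyclohexa-3',5'-dien]-2'-one A5. Two-electron reductive cleavage of one spiro C–O bond next to the ketone would then unveil 6.
- Merits: the site of the new C–O bond is fixed by the diazo carbon, so C2, C4 and phenoxyl homocoupling play no part. Addition of diazoalkanes across both oxygens of o-quinones to give benzodioxoles is a known reaction type.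
- Weak points: A4 costs three steps and is a hazardous diazo compound. Freed o-oxo carbenes of this kind contract by Wolff rearrangement. An electrophilic carbenoid is poorly matched with the electron-poor carbonyl oxygen of 2. A5 is an o-quinone monoketal that can dimerise by Diels–Alder reaction. The final reduction must spare six C–Br bonds, one of them on an enone. The sequence first oxidises and then reduces.
- Comparison: positional control is better here than in the chosen plan. The chosen plan makes the same C6–O bond redox-neutrally in one step instead of about five, and relies on the tautomerisation of 5 to sort the positions.

**Alternative 3:** The cut goes through ring A. Bonds C5–C6 and C2–C3 are opened, giving the aryloxyacetone 1-(2,3,4,5-tetrabromo-6-methoxyphenoxy)propan-2-one A6 (C1, C2 and C6 with the ether oxygen) and bromomalonaldehyde A7 (C3, C4 with its bromine, C5).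
- Forward key step: base would condense both α carbons of A6 with the two aldehyde groups of A7. Twofold dehydration would aromatise the ring to 4-bromo-2-(2,3,4,5-tetrabromo-6-methoxyphenoxy)phenol A8. Bromination at C2 and cleavage of the methyl ether would follow.
- Merits: the ether bond is made by alkylating a ring-B phenoxide at an unhindered sp3 carbon, so aryl ether formation is avoided altogether. Ring A is substituted by construction. The one late bromination has a single free activated position.
- Weak points: phenol synthesis from ketones and 1,3-dialdehydes is established for a nitro-substituted dialdehyde, but A7 is less electrophilic and base-sensitive. A6 has two different α positions, the aryloxy-bearing one more acidic and more hindered. The tetrabromoaryloxide is a good leaving group under the basic conditions. About five steps are needed.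
- Comparison: this road avoids radical chemistry and is better in predictability of the ring-A pattern. The chosen plan sets against it that no bromine has to be placed, no protecting group is needed and the step count is one.

Key step: step 1

Remark on the chemistry: carbon numbers follow the target, C1–C6 for ring A (hydroxyl at C1, ether at C6) and C1'–C6' for ring B (ether at C1', hydroxyl at C2'). The sp3 carbon C6 of dienone 5 is a transient racemic centre that disappears on tautomerisation, so no configuration is assigned. Quinone 2 is used as the recrystallised commercial reagent.

## Route

Step 1
Reactants: 1 2,4-dibromophenol; 2 tetrabromo-o-benzoquinone (3,4,5,6-tetrabromocyclohexa-3,5-diene-1,2-dione)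
Product: 6 3,4,5,6-tetrabromo-2-(3,5-dibromo-2-hydroxyphenoxy)phenol, via 2,4-dibromophenoxyl radical 3 (not isolated), via tetrabromosemiquinone radical 4 (not isolated), via coupled dienone 5 (not isolated)
Conditions: 1 (3 equiv), 2 (1 equiv, 0.02 M), degassed PhCF3, 450 nm LED, 15–20 °C, Ar, until the red colour of 2 has faded; evaporation, excess 1 removed by sublimation, chromatography on acid-washed silica
Reagents that add atoms: none
Why: Proposed new method: visible light excites only quinone 2, whose excited state (free or hydrogen-bonded to 1) takes the phenolic hydrogen atom of 1 by proton-coupled electron transfer and gives the geminate pair of phenoxyl 3 and neutral semiquinone 4; no aryloxide is present at any time, so addition–elimination at the bromine-bearing C4 or C5 of 2 is shut off. The six bromine atoms should speed spin inversion of the pair, and 4 can bond only through oxygen because all four of its ring carbons carry bromine, so collapse onto C6 of 3 gives dienone 5, which enolises to 6. The closest known reaction types are the photoaddition of hydrogen donors (aldehydes, ethers, alkylarenes) to o-quinones, which ends in the same collapse of a semiquinone oxygen onto the partner radical to give catechol monoesters and monoethers, the quinol ether adducts of hindered phenols with high-potential quinones, and the oxidative O–C(ortho) coupling of 2,4-dibromophenol itself; a phenoxyl radical as the carbon partner of an o-semiquinone has not been shown. No ring is closed and no stereocentre remains, since the sp3 carbon C6 of 5 forms as a racemate and is erased on tautomerisation. The step needs cross-coupling over homocoupling and C6 over C2 and C4: back transfer of hydrogen within the pair only returns 1 and 2, the hydrogen bond from the O–H of 4 to the oxygen of 3 holds the free oxygen of 4 over the ortho carbons and away from C4, and adducts at the bromine-bearing C2 or C4 cannot enolise and should revert by homolysis of the weak dienone C–O bond, whereas the C6 adduct is drained irreversibly by aromatisation. Quinone 2 is the limiting reagent and the only chromophore at 450 nm, so the colourless 6 is neither excited nor exposed to base, which protects it from closure to a dioxin, and the excess of 1 should outcompete 6 as hydrogen donor.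

## Compound list

1 | 2,4-dibromophenol | Oc1ccc(Br)cc1Br | starting material
2 | tetrabromo-o-benzoquinone (3,4,5,6-tetrabromocyclohexa-3,5-diene-1,2-dione) | O=C1C(=O)C(Br)=C(Br)C(Br)=C1Br | starting material
3 | 2,4-dibromophenoxyl radical | [O]c1ccc(Br)cc1Br | intermediate
4 | 3,4,5,6-tetrabromo-2-hydroxyphenoxyl radical (neutral tetrabromo-o-semiquinone) | [O]c1c(O)c(Br)c(Br)c(Br)c1Br | intermediate
5 | 2,4-dibromo-6-(2,3,4,5-tetrabromo-6-hydroxyphenoxy)cyclohexa-2,4-dien-1-one (racemic at C6) | O=C1C(Br)=CC(Br)=CC1Oc1c(O)c(Br)c(Br)c(Br)c1Br | intermediate
6 | 3,4,5,6-tetrabromo-2-(3,5-dibromo-2-hydroxyphenoxy)phenol | Oc1c(Br)cc(Br)cc1Oc1c(O)c(Br)c(Br)c(Br)c1Br | target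

## Step count and risk

Total step count: 1. Longest linear sequence: 1 step. The route has no step besides the key step, so the list of uncertain steps has this one entry.

**Step 1 (key step, proposed new method).** Three processes are most likely to go wrong.
- Loss of cross-selectivity: 3 and 4 may escape the solvent cage before they bond. Phenoxyl 3 would then couple with itself through O–C6 or C6–C6, while 4 disproportionates. This is likely because a pair born from a triplet must change spin before it can bond, and separation by diffusion competes with that.
- Erosion of the bromine pattern: bonding at the bromine-bearing C2 or C4 of 3 may be followed by loss of a bromine atom instead of reversion.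
- Over-oxidation: late in the reaction, when 1 is no longer in large excess over the product, hydrogen may be abstracted from the two hydroxyls of 6.

**Fallback (known chemistry, sets out from 2 and returns at 6).** It gives up the radical coupling and makes the ether by nucleophilic aromatic substitution before ring A is brominated.
- Quinone 2 is reduced with aqueous Na2S2O4 to 3,4,5,6-tetrabromobenzene-1,2-diol F1.
- The dianion of F1 (K2CO3, DMF, 90 °C, Ar) displaces fluoride from 2-fluorobenzaldehyde in an SNAr reaction. It should stop after one arylation, because the remaining phenoxide of 2-(2,3,4,5-tetrabromo-6-hydroxyphenoxy)benzaldehyde F2 is a far weaker nucleophile, and ring A of F2 has no leaving group ortho to the ether that could close a dioxin.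
- Dakin (Baeyer–Villiger) oxidation of F2 with mCPBA in CH2Cl2 gives 2-(2,3,4,5-tetrabromo-6-hydroxyphenoxy)phenyl formate F3, which is not isolated. HCl in methanol cleaves it, without base, to 3,4,5,6-tetrabromo-2-(2-hydroxyphenoxy)phenol F4.
- Bromination of F4 with two equivalents of Br2 in acetic acid at room temperature is steered by the ring-A hydroxyl to its ortho and para carbons C2 and C4, ring B having no free position, and gives 6.
- Its own weak points are the air sensitivity of the catechol dianion and the need for aryl over hydride migration in the Dakin step, which the ortho aryloxy group should favour.

## Further compounds

F1 | step 1 | 3,4,5,6-tetrabromobenzene-1,2-diol | Oc1c(O)c(Br)c(Br)c(Br)c1Br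
F2 | step 1 | 2-(2,3,4,5-tetrabromo-6-hydroxyphenoxy)benzaldehyde | O=Cc1ccccc1Oc1c(O)c(Br)c(Br)c(Br)c1Br
F3 | step 1 | 2-(2,3,4,5-tetrabromo-6-hydroxyphenoxy)phenyl formate | O=COc1ccccc1Oc1c(O)c(Br)c(Br)c(Br)c1Br
F4 | step 1 | 3,4,5,6-tetrabromo-2-(2-hydroxyphenoxy)phenol | Oc1ccccc1Oc1c(O)c(Br)c(Br)c(Br)c1Br
A1 | alternative 1 | tetrabromothiophene 1,1-dioxide | O=S1(=O)C(Br)=C(Br)C(Br)=C1Br
A2 | alternative 1 | 2-[(2-methoxyphenoxy)ethynyl]-4,4,5,5-tetramethyl-1,3,2-dioxaborolane | COc1ccccc1OC#CB1OC(C)(C)C(C)(C)O1
A3 | alternative 1 | 2-[2,3,4,5-tetrabromo-6-(2-methoxyphenoxy)phenyl]-4,4,5,5-tetramethyl-1,3,2-dioxaborolane | COc1ccccc1Oc1c(B2OC(C)(C)C(C)(C)O2)c(Br)c(Br)c(Br)c1Br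
A4 | alternative 2 | 2,4-dibromo-6-diazocyclohexa-2,4-dien-1-one | O=C1C(Br)=CC(Br)=CC1=[N+]=[N-]
A5 | alternative 2 | 3',5',4,5,6,7-hexabromospiro[1,3-benzodioxole-2,1'-cyclohexa-3',5'-dien]-2'-one | O=C1C(Br)=CC(Br)=CC12Oc3c(Br)c(Br)c(Br)c(Br)c3O2
A6 | alternative 3 | 1-(2,3,4,5-tetrabromo-6-methoxyphenoxy)propan-2-one | CC(=O)COc1c(OC)c(Br)c(Br)c(Br)c1Br
A7 | alternative 3 | bromomalonaldehyde (2-bromopropanedial) | O=CC(Br)C=O
A8 | alternative 3 | 4-bromo-2-(2,3,4,5-tetrabromo-6-methoxyphenoxy)phenol | Oc1ccc(Br)cc1Oc1c(OC)c(Br)c(Br)c(Br)c1Br
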